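The readings were generated by integration with made-up constants; noise was put on by code.

The theta run served me as a clock for the four new flasks.

| flask | substrate | reagent | temperature | remark | time |
|---|---|---|---|---|---|
| theta | 14 mM | 35 mM | 95 °C | run made earlier |  |
| epsilon | 20 mM | 35 mM | 106 °C | run made earlier |  |
| beta | 31 mM | 35 mM | 95 °C | run made earlier |  |
| delta | 14 mM | 52 mM | 106 °C | run made earlier |  |
| grey | 14 mM | 35.0 mM | 100 °C | everything together at the start | 80 min |
| ochre | 14 mM | 35.0 mM (fed, over 1.0 h) | 100 °C | all else is in the flask from the start; the feed brings no volume worth counting | 80 min |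
| green | 14 mM (fed, over 1.0 h) | 35.0 mM | 100 °C | all else is in the flask from the start; the feed brings no volume worth counting | 80 min |
| blue | 14 mM (fed, over 1.0 h) | 35.0 mM |  | the addition at 80 °C, then warmed to 100 °C; the feed brings no volume worth counting | 80 min |

| run | time / min | product / % | resting dimer / % |
|---|---|---|---|
| theta | 4.00 | 4.2 | 38.9 |
| theta | 12.0 | 11.0 | 33.5 |
| theta | 20.0 | 18.4 | 29.9 |
| theta | 30.0 | 24.9 | 24.3 |
| theta | 50.0 | 37.4 | 16.7 |
| epsilon | 10.0 | 15.9 | 40.1 |
| epsilon | 20.0 | 27.9 | 28.7 |
| epsilon | 30.0 | 37.5 | 21.3 |
| epsilon | 40.0 | 45.8 | 15.6 |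
| epsilon | 50.0 | 51.6 | 11.4 |
| beta | 10.0 | 7.3 | 49.2 |
| beta | 20.0 | 13.7 | 43.5 |
| beta | 30.0 | 19.4 | 38.0 |
| beta | 40.0 | 24.7 | 34.1 |
| beta | 50.0 | 29.6 | 30.3 |
| delta | 10.0 | 24.7 | 29.1 |
| delta | 20.0 | 43.9 | 16.2 |
| delta | 30.0 | 57.0 | 8.8 |
| delta | 40.0 | 66.3 | 4.8 |
| delta | 50.0 | 72.2 | 2.3 |

(each reading ± 0.3 percentage points)

- percent here means substrate units held: one resting dimer counts as two
- what may be going on: 2 substrate <-> resting dimer; substrate <-> dormant form; substrate + reagent -> product

- which flask leads in share of product in product plus resting dimer ("all alike" within 1.5 percentage points) (grey / ochre / green / blue / all alike)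
- share of product in product plus resting dimer at the end, grey
- share of product in product plus resting dimer at the end, ochre
- share of product in product plus resting dimer at the end, green
- share of product in product plus resting dimer at the end, blue

Theta, in slow motion, went like this. In the first instants substrate joined into resting dimer: by 4.00 min the dimer held 38.9% and product 4.2%. Through the middle the dimer fell at 0.0184 min⁻¹, which put its start near 41.9%. Product, taken as a first-order loss of whatever was not yet product, grew at 0.00937 min⁻¹, so the dimer drained faster than product filled. Reagent could lose 40.0% of itself at most, which is no true excess, but I accepted that error, treated the step as roughly pseudo-first-order and scaled by the reagent charged.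

Scaled so, delta's product rate was 1.95 times theta's. Interpolating its logarithm gave me the clock factor, the theta minutes that pass in one flask minute at 100 °C: 1.36. At 80 °C it was 0.401.

For the end I replaced each steady feed by its mean, the whole charge entering at mid-feed, which left a stay of 50.0 min. Reckoned in theta time, grey ran 108 min, and ochre and green ran 67.8 min. Blue ran 39.2 min, of which 27.1 min came from its hot 20.0 min. My clock put product at 63.8% for grey, 47.0% for ochre and green, and 30.7% for blue. My shares of product in product plus dimer were 91.8% for grey, 79.6% for ochre and green, and 60.1% for blue.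

The forecast named grey as leader, with grey 93.5%, ochre 80% “because reagent comes late”, green 79% and blue 58%.

The flasks gave grey 92.0%, ochre 80.3%, green 79.7% and blue 58.3%.

    2 substrate ⇌ resting dimer, settled at all times (K = 53.0 L mol⁻¹, ΔH = 40.0 kJ mol⁻¹)
    substrate ⇌ dormant form (K = 1.90, k = 1.10 × 10⁻⁴ s⁻¹, Ea = 123 kJ mol⁻¹, ΔH = −33.0 kJ mol⁻¹)
    substrate + reagent → product (k = 0.0120 L mol⁻¹ s⁻¹, Ea = 84.0 kJ mol⁻¹)
    (constants at 100 °C)

Ochre and green ended with product at 43.2% and 47.2%, where my clock had 47.0%. Grey stopped at 65.0 min comes to 88.1 min in theta time at clock factor 1.36, which reckons to a share of 87.2%. That flask stood 5 points under grey's end, at 87.0%.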